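**Retrosynthetic overview**

- The target is a (3S)-isoflavan. After the pyran ring exists, only reductive deletion of a C2 alkoxy group and O-deallylation remain.
- Key disconnection: the pyran ring (O1–C2–C3–C4–C4a–C8a) is opened across C3–C4 and O1–C2 by a retro-hetero-Diels–Alder reaction. This gives a ring A o-quinone methide and a ring B (E)-β-aryl enol ether that carries a trans-2-phenylcyclohexyl auxiliary on oxygen.
- Enabling feature: in ring A the benzylic carbon C4 is ortho to the ring oxygen O1 (on C8a) and para to the C7 oxygen, so O1=C8a–C4a=C4 is an easily formed, donor-stabilised 1-oxadiene. C2–C3, bearing the electron-rich ring B, is the image of an enol ether at a higher oxidation level.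
- Hidden symmetry: rings A and B are the same 4-substituted 2-prenylresorcinol. Both partners therefore diverge from one aldehyde, made from resorcinol by two directed ortho-metalations (prenyl between the two oxygens, then formyl).
- Ring order: rings A and B are aromatic from the start; the pyran ring (ring C) is the only ring made and is closed last.

Key step: step 11

Assumption: the facial sense of the auxiliary is taken from the usual model for enol ethers of trans-2-phenylcyclohexanol (s-trans conformer, attack anti to the phenyl group), which for the (1S,2R)-alcohol on the (E)-alkene predicts 3S.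
Remark: chroman locants (O1, C2, C3, C4, C4a, C5–C8, C8a) are used for rings A and C and primed locants for ring B; prenyl = 3-methylbut-2-en-1-yl, allyl = prop-2-en-1-yl.

**Step 1**
Reactants: 1 resorcinol
Product: 2 1,3-bis(methoxymethoxy)benzene
Conditions: MOMCl, i-Pr2NEt, CH2Cl2, 0 °C to rt
Reagents that add atoms: chloromethyl methyl ether, COCCl
Why: Williamson-type O-alkylation of both phenols installs the MOM ethers that act as ortho-directing groups in steps 2 and 3.

**Step 2**
Reactants: 2 1,3-bis(methoxymethoxy)benzene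
Product: 4 1,3-bis(methoxymethoxy)-2-(3-methylbut-2-en-1-yl)benzene, via aryllithium 3 (not isolated)
Conditions: n-BuLi, THF, 0 °C to rt; then CuI (10 mol %), prenyl bromide, −78 °C to rt
Reagents that add atoms: prenyl bromide (1-bromo-3-methylbut-2-ene), CC(C)=CCBr
Why: Directed ortho-metalation occurs at the carbon flanked by both MOM ethers, and copper-mediated allylic substitution should place the linear prenyl group there, which is the C8 and C3' pattern of both aromatic rings.

**Step 3**
Reactants: 4 1,3-bis(methoxymethoxy)-2-(3-methylbut-2-en-1-yl)benzene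
Product: 6 2,4-bis(methoxymethoxy)-3-(3-methylbut-2-en-1-yl)benzaldehyde, via aryllithium 5 (not isolated)
Conditions: n-BuLi, TMEDA, THF, −20 to 0 °C; then DMF, −78 °C to rt; H2O
Reagents that add atoms: N,N-dimethylformamide, CN(C)C=O
Why: A second directed ortho-metalation can only take place at one of the two equivalent positions ortho to a MOM ether, and formylation of the aryllithium with DMF adds the carbon that becomes C4 (ring A half) or C3 (ring B half).

**Step 4**
Reactants: 6 2,4-bis(methoxymethoxy)-3-(3-methylbut-2-en-1-yl)benzaldehyde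
Product: 7 2,4-dihydroxy-3-(3-methylbut-2-en-1-yl)benzaldehyde
Conditions: HCl (2 M aq.), MeOH, 40 °C, short reaction time
Reagents that add atoms: none
Why: Acid-catalysed cleavage of the two aryl MOM acetals in dilute methanolic acid should be faster than acid-promoted cyclisation of the prenyl group onto a neighbouring phenol.

**Step 5**
Reactants: 7 2,4-dihydroxy-3-(3-methylbut-2-en-1-yl)benzaldehyde
Product: 8 2,4-bis(allyloxy)-3-(3-methylbut-2-en-1-yl)benzaldehyde
Conditions: allyl bromide (2.5 equiv), K2CO3, DMF, 50 °C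
Reagents that add atoms: allyl bromide, C=CCBr
Why: Exhaustive Williamson O-allylation gives ethers that tolerate organometallics and Lewis acids and can be removed at the end without acid.

**Step 6**
Reactants: 8 2,4-bis(allyloxy)-3-(3-methylbut-2-en-1-yl)benzaldehyde
Product: 9 1-[(E)-2-iodoethenyl]-2,4-bis(allyloxy)-3-(3-methylbut-2-en-1-yl)benzene
Conditions: CrCl2, CHI3, THF/1,4-dioxane, 0 °C to rt
Reagents that add atoms: iodoform, IC(I)I
Why: Takai olefination of an aromatic aldehyde is expected to give predominantly the (E)-vinyl iodide, with the aldehyde carbon becoming C3 and the iodoform carbon C2 of the target; the E geometry later fixes C3 relative to the auxiliary-controlled face.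

**Step 7**
Reactants: 9 1-[(E)-2-iodoethenyl]-2,4-bis(allyloxy)-3-(3-methylbut-2-en-1-yl)benzene; 10 (1S,2R)-trans-2-phenylcyclohexan-1-ol
Product: 11 1-[(E)-2-{[(1S,2R)-2-phenylcyclohexyl]oxy}ethenyl]-2,4-bis(allyloxy)-3-(3-methylbut-2-en-1-yl)benzene
Conditions: CuI (10 mol %), 3,4,7,8-tetramethyl-1,10-phenanthroline (20 mol %), Cs2CO3, toluene, 80 °C
Reagents that add atoms: none
Why: Ullmann-type C–O coupling of a vinyl iodide with an alcohol under CuI/phenanthroline catalysis proceeds with retention of alkene geometry, so the E configuration is carried into the enol ether and the auxiliary is attached through oxygen without touching its stereocentres.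

**Step 8**
Reactants: 7 2,4-dihydroxy-3-(3-methylbut-2-en-1-yl)benzaldehyde
Product: 12 4-(allyloxy)-2-hydroxy-3-(3-methylbut-2-en-1-yl)benzaldehyde
Conditions: allyl bromide (1.05 equiv), KHCO3, MeCN, 60 °C
Reagents that add atoms: allyl bromide, C=CCBr
Why: The 4-OH (para to the formyl group, not hydrogen-bonded) is more acidic and more accessible than the chelated 2-OH, so one equivalent of allyl bromide with a weak base should alkylate it regioselectively and leave free the phenol that becomes O1.

**Step 9**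
Reactants: 12 4-(allyloxy)-2-hydroxy-3-(3-methylbut-2-en-1-yl)benzaldehyde
Product: 13 3-(allyloxy)-6-formyl-2-(3-methylbut-2-en-1-yl)phenyl tert-butyl carbonate
Conditions: Boc2O, i-Pr2NEt, DMAP (5 mol %), CH2Cl2, 0 °C to rt
Reagents that add atoms: di-tert-butyl dicarbonate, CC(C)(C)OC(=O)OC(=O)OC(C)(C)C
Why: DMAP-catalysed O-acylation of the remaining phenol gives the aryl tert-butyl carbonate that serves as the latent leaving group for o-quinone methide generation.

**Step 10**
Reactants: 13 3-(allyloxy)-6-formyl-2-(3-methylbut-2-en-1-yl)phenyl tert-butyl carbonate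
Product: 14 3-(allyloxy)-6-(hydroxymethyl)-2-(3-methylbut-2-en-1-yl)phenyl tert-butyl carbonate
Conditions: NaBH4, CeCl3·7H2O, MeOH/THF, −78 °C; pH 7 buffer
Reagents that add atoms: none
Why: Luche-type 1,2-reduction at −78 °C reduces only the aldehyde and keeps the product metal-bound until a neutral quench, so the Boc group should not yet migrate, while the aryl carbonate, allyl ether and prenyl group are inert to NaBH4.

**Step 11**
Reactants: 14 3-(allyloxy)-6-(hydroxymethyl)-2-(3-methylbut-2-en-1-yl)phenyl tert-butyl carbonate (1.5 equiv); 11 1-[(E)-2-{[(1S,2R)-2-phenylcyclohexyl]oxy}ethenyl]-2,4-bis(allyloxy)-3-(3-methylbut-2-en-1-yl)benzene (1.0 equiv)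
Product: 17 (2R,3S)-7-(allyloxy)-3-[2,4-bis(allyloxy)-3-(3-methylbut-2-en-1-yl)phenyl]-8-(3-methylbut-2-en-1-yl)-2-{[(1S,2R)-2-phenylcyclohexyl]oxy}chromane, via chloromagnesium phenoxide 15 (not isolated), via o-quinone methide 16 (not isolated)
Conditions: t-BuMgCl (1.5 equiv), toluene/THF, −78 °C, slow warming to rt; aq. NH4Cl
Reagents that add atoms: none
Why: t-BuMgCl deprotonates the benzylic alcohol of 14, the Boc group shifts from the phenolic to the benzylic oxygen (15), and 1,4-elimination of tert-butyl carbonate from the magnesium phenoxide releases o-quinone methide 16 below room temperature, which is trapped by enol ether 11 in an inverse-electron-demand hetero-Diels–Alder reaction. The closest known reaction type is the low-temperature, magnesium-mediated generation of o-quinone methides from O-Boc salicyl alcohols and their diastereoselective [4+2] cycloaddition with enol ethers of trans-2-phenylcyclohexanol. The pyran ring is closed by a concerted, asynchronous intermolecular [4π+2π] cycloaddition of the 1-oxadiene O1=C8a–C4a=C4 with C2=C3, which forms C4–C3 and O1–C2 in one event. C3 is set by the auxiliary: in the s-trans enol ether the phenyl group of the (1S,2R)-2-phenylcyclohexyl unit covers one π-face, so the methide carbon should bond to the open face of the aryl-bearing carbon and give 3S, while C2 (2R, trans to the aryl group) follows from suprafacial addition to the E double bond and is deleted in step 12. Regioselectivity (aryl at C3, not C2) is secured by the alkoxy donor, which puts the largest HOMO coefficient on the aryl-bearing carbon, matched with the electrophilic methide carbon; the prenyl groups and allyl ethers are unactivated alkenes and should not compete. Chemoselectivity against self-condensation of 16 needs its slow release in the presence of 11, which the temperature-gated Boc shift provides.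

**Step 12**
Reactants: 17 (2R,3S)-7-(allyloxy)-3-[2,4-bis(allyloxy)-3-(3-methylbut-2-en-1-yl)phenyl]-8-(3-methylbut-2-en-1-yl)-2-{[(1S,2R)-2-phenylcyclohexyl]oxy}chromane
Product: 19 (3S)-7-(allyloxy)-3-[2,4-bis(allyloxy)-3-(3-methylbut-2-en-1-yl)phenyl]-8-(3-methylbut-2-en-1-yl)chromane, via oxocarbenium ion 18 (not isolated)
Conditions: Et3SiH, BF3·OEt2, CH2Cl2, −78 °C; aq. NaHCO3
Reagents that add atoms: none
Why: BF3 ionises the exocyclic acetal C2–O bond (the auxiliary oxygen is the more basic one) to the cyclic oxocarbenium ion 18, which Et3SiH should reduce at −78 °C faster than it can lose the C3 proton, so C2 becomes the chroman methylene and C3 keeps its S configuration (ionic hydrogenation of a 2-alkoxychroman).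

**Step 13**
Reactants: 19 (3S)-7-(allyloxy)-3-[2,4-bis(allyloxy)-3-(3-methylbut-2-en-1-yl)phenyl]-8-(3-methylbut-2-en-1-yl)chromane
Product: 20 (3S)-3-[2,4-dihydroxy-3-(3-methylbut-2-en-1-yl)phenyl]-8-(3-methylbut-2-en-1-yl)-3,4-dihydro-2H-chromen-7-ol
Conditions: Pd(PPh3)4 (5 mol %), morpholine (excess), THF, rt
Reagents that add atoms: none
Why: Zerovalent palladium ionises the three aryl allyl ethers to π-allyl complexes that morpholine scavenges (Tsuji–Trost deallylation), which frees the three phenols under non-acidic conditions that should neither cyclise the ortho-prenyl phenols nor touch the C-prenyl groups or C3.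

**Compound list**

1 | resorcinol (benzene-1,3-diol) | Oc1cccc(O)c1 | starting material
2 | 1,3-bis(methoxymethoxy)benzene | COCOc1cccc(OCOC)c1 | intermediate
3 | [2,6-bis(methoxymethoxy)phenyl]lithium | [Li]c1c(OCOC)cccc1OCOC | intermediate
4 | 1,3-bis(methoxymethoxy)-2-(3-methylbut-2-en-1-yl)benzene | COCOc1cccc(OCOC)c1CC=C(C)C | intermediate
5 | [2,4-bis(methoxymethoxy)-3-(3-methylbut-2-en-1-yl)phenyl]lithium | [Li]c1ccc(OCOC)c(CC=C(C)C)c1OCOC | intermediate
6 | 2,4-bis(methoxymethoxy)-3-(3-methylbut-2-en-1-yl)benzaldehyde | COCOc1ccc(C=O)c(OCOC)c1CC=C(C)C | intermediate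
7 | 2,4-dihydroxy-3-(3-methylbut-2-en-1-yl)benzaldehyde | CC(C)=CCc1c(O)ccc(C=O)c1O | intermediate
8 | 2,4-bis(allyloxy)-3-(3-methylbut-2-en-1-yl)benzaldehyde | C=CCOc1ccc(C=O)c(OCC=C)c1CC=C(C)C | intermediate
9 | 1-[(E)-2-iodoethenyl]-2,4-bis(allyloxy)-3-(3-methylbut-2-en-1-yl)benzene | C=CCOc1ccc(/C=C/I)c(OCC=C)c1CC=C(C)C | intermediate
10 | (1S,2R)-trans-2-phenylcyclohexan-1-ol | O[C@H]1CCCC[C@@H]1c1ccccc1 | starting material
11 | 1-[(E)-2-{[(1S,2R)-2-phenylcyclohexyl]oxy}ethenyl]-2,4-bis(allyloxy)-3-(3-methylbut-2-en-1-yl)benzene | C=CCOc1ccc(/C=C/O[C@H]2CCCC[C@@H]2c2ccccc2)c(OCC=C)c1CC=C(C)C | intermediate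
12 | 4-(allyloxy)-2-hydroxy-3-(3-methylbut-2-en-1-yl)benzaldehyde | C=CCOc1ccc(C=O)c(O)c1CC=C(C)C | intermediate
13 | 3-(allyloxy)-6-formyl-2-(3-methylbut-2-en-1-yl)phenyl tert-butyl carbonate | C=CCOc1ccc(C=O)c(OC(=O)OC(C)(C)C)c1CC=C(C)C | intermediate
14 | 3-(allyloxy)-6-(hydroxymethyl)-2-(3-methylbut-2-en-1-yl)phenyl tert-butyl carbonate | C=CCOc1ccc(CO)c(OC(=O)OC(C)(C)C)c1CC=C(C)C | intermediate
15 | chloromagnesium 3-(allyloxy)-6-{[(tert-butoxycarbonyl)oxy]methyl}-2-(3-methylbut-2-en-1-yl)phenoxide | C=CCOc1ccc(COC(=O)OC(C)(C)C)c(O[Mg]Cl)c1CC=C(C)C | intermediate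
16 | 3-(allyloxy)-6-methylidene-2-(3-methylbut-2-en-1-yl)cyclohexa-2,4-dien-1-one (o-quinone methide) | C=CCOC1=C(CC=C(C)C)C(=O)C(=C)C=C1 | intermediate
17 | (2R,3S)-7-(allyloxy)-3-[2,4-bis(allyloxy)-3-(3-methylbut-2-en-1-yl)phenyl]-8-(3-methylbut-2-en-1-yl)-2-{[(1S,2R)-2-phenylcyclohexyl]oxy}chromane | C=CCOc1ccc2c(c1CC=C(C)C)O[C@@H](O[C@H]3CCCC[C@@H]3c3ccccc3)[C@@H](C2)c2ccc(OCC=C)c(CC=C(C)C)c2OCC=C | intermediate
18 | (3S)-7-(allyloxy)-3-[2,4-bis(allyloxy)-3-(3-methylbut-2-en-1-yl)phenyl]-8-(3-methylbut-2-en-1-yl)-3,4-dihydrochromenylium (O1=C2 oxocarbenium ion) | C=CCOc1ccc2c(c1CC=C(C)C)[O+]=C[C@@H](C2)c1ccc(OCC=C)c(CC=C(C)C)c1OCC=C | intermediate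
19 | (3S)-7-(allyloxy)-3-[2,4-bis(allyloxy)-3-(3-methylbut-2-en-1-yl)phenyl]-8-(3-methylbut-2-en-1-yl)chromane | C=CCOc1ccc2c(c1CC=C(C)C)OC[C@@H](C2)c1ccc(OCC=C)c(CC=C(C)C)c1OCC=C | intermediate
20 | (3S)-3-[2,4-dihydroxy-3-(3-methylbut-2-en-1-yl)phenyl]-8-(3-methylbut-2-en-1-yl)-3,4-dihydro-2H-chromen-7-ol | CC(C)=CCc1c(O)ccc([C@H]2COc3c(ccc(O)c3CC=C(C)C)C2)c1O | target

**Step count and risks**

Total step count: 13. Longest linear sequence: 10 steps (1–4, then 5–7 or 8–10, then 11–13).

Steps most likely to fail: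

1. Step 11. The auxiliary may discriminate poorly between the faces of the conjugated, hindered β-aryl enol ether, or self-condensation of the o-quinone methide may outrun the cycloaddition. The fallback sets C3 by an Evans-type oxazolidinone alkylation and closes the pyran ring by etherification; it sets out from 11 and 14 and comes back at 19.
 - Enol ether 11 is hydrolysed (1 M HCl, THF, rt; the auxiliary alcohol is recovered) to 2-[2,4-bis(allyloxy)-3-(3-methylbut-2-en-1-yl)phenyl]acetaldehyde F1.
 - Pinnick oxidation (NaClO2, NaH2PO4, 2-methylbut-2-ene, t-BuOH/H2O) gives [2,4-bis(allyloxy)-3-(3-methylbut-2-en-1-yl)phenyl]acetic acid F2.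
 - Coupling through the pivaloyl mixed anhydride with lithiated (S)-4-benzyl-1,3-oxazolidin-2-one gives (4S)-4-benzyl-3-{[2,4-bis(allyloxy)-3-(3-methylbut-2-en-1-yl)phenyl]acetyl}-1,3-oxazolidin-2-one F3.
 - Alcohol 14 is converted by an Appel reaction (CBr4, PPh3, CH2Cl2, 0 °C) into 3-(allyloxy)-6-(bromomethyl)-2-(3-methylbut-2-en-1-yl)phenyl tert-butyl carbonate F4.
 - The sodium enolate of F3 (NaHMDS, THF, −78 °C) should be alkylated by F4 on the face away from the benzyl group to give the (2S)-configured alkylated imide F5.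
 - LiBH4 (THF/MeOH, 0 °C) followed by K2CO3/MeOH should remove the oxazolidinone reductively and cleave the aryl carbonate to give (2S)-3-[4-(allyloxy)-2-hydroxy-3-(3-methylbut-2-en-1-yl)phenyl]-2-[2,4-bis(allyloxy)-3-(3-methylbut-2-en-1-yl)phenyl]propan-1-ol F6.
 - Mitsunobu etherification (PPh3, DIAD, THF, 0 °C) closes the O1–C2 bond at the primary carbon without touching the stereocentre and gives 19.

2. Step 12. The oxocarbenium ion may lose the C3 proton (erosion of enantiomeric purity through an enol ether), or ionisation may occur at the endocyclic C–O bond and open the ring. The fallback replaces hydride capture of the cation by hydrolysis, carbonyl reduction and re-closure; it sets out from 17 and comes back at 19.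
 - Mild hydrolysis of 17 (PPTS, acetone/H2O, 50 °C; auxiliary recovered) gives (3S)-7-(allyloxy)-3-[2,4-bis(allyloxy)-3-(3-methylbut-2-en-1-yl)phenyl]-8-(3-methylbut-2-en-1-yl)chroman-2-ol F7.
 - F7 is reduced at once through its open hydroxy-aldehyde form (NaBH4, EtOH, 0 °C) to the phenol alcohol (2S)-3-[4-(allyloxy)-2-hydroxy-3-(3-methylbut-2-en-1-yl)phenyl]-2-[2,4-bis(allyloxy)-3-(3-methylbut-2-en-1-yl)phenyl]propan-1-ol F6.
 - Mitsunobu etherification (PPh3, DIAD, THF, 0 °C) returns 19.

3. Step 7. C–O coupling with the hindered secondary alcohol may be slow, so that dehydroiodination to the aryl alkyne or loss of alkene geometry takes over. The fallback makes the C=C bond by olefination instead of the C–O bond by coupling; it sets out from 8 and 10 and comes back at 11.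
 - Alcohol 10 is converted with paraformaldehyde and TMSCl (CH2Cl2, 0 °C to rt) into [(1R,2S)-2-(chloromethoxy)cyclohexyl]benzene F8.
 - PPh3 (toluene, 80 °C) gives ({[(1S,2R)-2-phenylcyclohexyl]oxy}methyl)triphenylphosphonium chloride F9.
 - The ylide (KHMDS, THF, −78 °C) reacts with aldehyde 8 in a Wittig reaction to give 11 together with its geometric isomer 1-[(Z)-2-{[(1S,2R)-2-phenylcyclohexyl]oxy}ethenyl]-2,4-bis(allyloxy)-3-(3-methylbut-2-en-1-yl)benzene F10.
 - F10 is separated by chromatography and recycled by iodine-catalysed equilibration towards the E isomer.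

**Further compounds**

F1 | step 11 | 2-[2,4-bis(allyloxy)-3-(3-methylbut-2-en-1-yl)phenyl]acetaldehyde | C=CCOc1ccc(CC=O)c(OCC=C)c1CC=C(C)C
F2 | step 11 | [2,4-bis(allyloxy)-3-(3-methylbut-2-en-1-yl)phenyl]acetic acid | C=CCOc1ccc(CC(=O)O)c(OCC=C)c1CC=C(C)C
F3 | step 11 | (4S)-4-benzyl-3-{[2,4-bis(allyloxy)-3-(3-methylbut-2-en-1-yl)phenyl]acetyl}-1,3-oxazolidin-2-one | C=CCOc1ccc(CC(=O)N2[C@@H](Cc3ccccc3)COC2=O)c(OCC=C)c1CC=C(C)C
F4 | step 11 | 3-(allyloxy)-6-(bromomethyl)-2-(3-methylbut-2-en-1-yl)phenyl tert-butyl carbonate | C=CCOc1ccc(CBr)c(OC(=O)OC(C)(C)C)c1CC=C(C)C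
F5 | step 11 | (4S)-4-benzyl-3-{(2S)-2-[2,4-bis(allyloxy)-3-(3-methylbut-2-en-1-yl)phenyl]-3-[4-(allyloxy)-2-[(tert-butoxycarbonyl)oxy]-3-(3-methylbut-2-en-1-yl)phenyl]propanoyl}-1,3-oxazolidin-2-one | C=CCOc1ccc([C@H](Cc2ccc(OCC=C)c(CC=C(C)C)c2OC(=O)OC(C)(C)C)C(=O)N2[C@@H](Cc3ccccc3)COC2=O)c(OCC=C)c1CC=C(C)C
F6 | step 11 | (2S)-3-[4-(allyloxy)-2-hydroxy-3-(3-methylbut-2-en-1-yl)phenyl]-2-[2,4-bis(allyloxy)-3-(3-methylbut-2-en-1-yl)phenyl]propan-1-ol | C=CCOc1ccc([C@H](Cc2ccc(OCC=C)c(CC=C(C)C)c2O)CO)c(OCC=C)c1CC=C(C)C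
F7 | step 12 | (3S)-7-(allyloxy)-3-[2,4-bis(allyloxy)-3-(3-methylbut-2-en-1-yl)phenyl]-8-(3-methylbut-2-en-1-yl)chroman-2-ol (anomeric mixture at C2) | C=CCOc1ccc2c(c1CC=C(C)C)OC(O)[C@@H](C2)c1ccc(OCC=C)c(CC=C(C)C)c1OCC=C
F8 | step 7 | [(1R,2S)-2-(chloromethoxy)cyclohexyl]benzene | ClCO[C@H]1CCCC[C@@H]1c1ccccc1
F9 | step 7 | ({[(1S,2R)-2-phenylcyclohexyl]oxy}methyl)triphenylphosphonium chloride | [Cl-].c1ccc(cc1)[P+](CO[C@H]1CCCC[C@@H]1c1ccccc1)(c1ccccc1)c1ccccc1
F10 | step 7 | 1-[(Z)-2-{[(1S,2R)-2-phenylcyclohexyl]oxy}ethenyl]-2,4-bis(allyloxy)-3-(3-methylbut-2-en-1-yl)benzene | C=CCOc1ccc(/C=C\O[C@H]2CCCC[C@@H]2c2ccccc2)c(OCC=C)c1CC=C(C)C
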